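The easy step comes first: partner B, once present, meets either starting material, which gives open intermediate, or partner A, which wastes it.

| setting | Saturday's | Monday's | Sunday's | Friday's |
|---|---|---|---|---|
| starting material | 2.0 mM | 2.0 mM | 2.0 mM | 2.0 mM |
| partner A | 4.00 mM | 4.00 mM (fed, over 2.00 s) | 4.00 mM | 4.00 mM |
| partner B | 2.00 mM | 2.00 mM | 2.00 mM (fed, over 2.00 s) | 2.00 mM |
| remark | one stirred flow tank at steady state, fed with the mixture as stated, mean residence time 4.0 s | a stirred flask in which partner A is dosed at a steady rate over 2.00 s without added volume, worked up at 4.0 s | all but partner B at the start; partner B goes in evenly over 2.00 s, the run ends at 4.0 s | a closed flask charged with all of it at once and left for 4.0 s |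
| time |  | 4.0 s | 4.0 s | 4.0 s |

    starting material + partner B → open intermediate (k1 = 65.3 /M/s)
    partner A + target ⇌ idle adduct, settled at all times (K2 = 450 /M)
    partner B + partner A → second intermediate (k3 = 109 /M/s)
    target ⇌ isomer of the product (K4 = 1.93, k4 = 0.0591 /s)
    2 second intermediate → homo product (k5 = 79.8 /M/s)
    open intermediate + second intermediate ⇌ target (K6 = 300 /M, k6 = 89.4 /M/s)

- amounts and yields of target count idle adduct too
- a step written with two of one species runs at k times the square of its concentration and takes two of it each time
- the stated concentrations are those of everything mixed, before any reaction; amounts are the same in each set-up
- the feed brings no volume worth counting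
- run time (Monday's): 4.0 s

- the set-up with the highest amount of open intermediate at the outlet or at the end, in percent of the starting material put in ("none" if the first two lie within 2 percentage points) (Saturday's / Monday's / Sunday's / Friday's / none)
- amount of open intermediate at the outlet or at the end, in percent of the starting material put in, Saturday's
- amount of open intermediate at the outlet or at the end, in percent of the starting material put in, Monday's
- amount of open intermediate at the outlet or at the end, in percent of the starting material put in, Sunday's
- amount of open intermediate at the outlet or at the end, in percent of the starting material put in, Friday's

By hand I reckoned Friday's and Monday's flasks, holding starting material at its charge and partner A at its charge or, in Monday's flask, on its dosing ramp. Each route consumes partner B by a pseudo-first-order rate, a rate constant times a concentration, and I summed each rate over the run. The route through starting material gave 0.522 in both flasks. The route through partner A gave 1.74 in Friday's flask. In Monday's flask it gave 1.31, since the late dosing leaves the equivalent of 3.00 s at full charge.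

The quantity I carried was the exposure share, the starting-material sum divided by the sum of both routes: 28.5 % for Monday's flask and 23.0 % for Friday's. Multiplying each share by the fraction of partner B consumed, 84.0 % on Monday's and 89.6 % on Friday's, gave the starting material opened: 24.0 % on Monday's and 20.7 % on Friday's. Some of that material moves on to target, so I expected somewhat less open intermediate, and I expected Monday's to lead Friday's. I did not reckon the other two flasks.

The forecast chose Monday's, with 22 % there, 17 % for Sunday's, 16.5 % for Friday's and 13.6 % for Saturday's. Its grounds were: “dosing A slowly leaves more B for the starting material”.

The simulation gave Monday's as best, with 22.9 % there, 16.2 % for Sunday's, 17.5 % for Friday's and 13.8 % for Saturday's.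

Monday's flask kept 74.2 % of its starting material and Friday's flask kept 79.6 %, so 25.8 % and 20.4 % had opened, against the 24.0 % and 20.7 % I had reckoned from exposure shares of 28.5 % and 23.0 %. The shrinking supply of partner B was a part of what held open intermediate down: in Monday's flask open intermediate stood at 22.9 %, against 34.9 % without that shrinkage, and in Saturday's tank it stood at 13.8 %, against 27.7 % without it.

The numbers are made up; the run is a simulation.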